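**Strategy**

Everything rests on disconnecting the enol-ether bond O–C3 of the 3(2H)-furanone (ring atoms O, C3, C2, C1, C10; germacrane numbering). This reveals 32, a ten-membered carbocycle that already carries the trans-fused methylene lactone and the tiglate and holds a C1 ketone conjugated to a C2≡C3 alkyne next to the free C10 tertiary alcohol. A gold-catalysed transannular 5-endo-dig hydroalkoxylation isomerises this strained α′-hydroxy ynone directly into the target, closing the furanone as the last ring. Compound 32 is built from (S)-citramalic acid, a succinate aldol, a (Z)-enynylzinc reagent and an intramolecular Nozaki–Hiyama–Kishi alkynylation.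

Key step: step 19

Remark on numbering: atom labels follow germacrane numbering of the target: C1 ring ketone, C2=C3 furanone double bond, C4=C5 ring alkene, C6 carbinol bearing the tiglate, C7/C8 lactone ring fusion, C9 methylene, C10 quaternary carbon, C11=C13 exocyclic methylene, C12 lactone carbonyl. The target is (6S,7R,8S,10S).
Assumption: (S)-citramalic acid, (R)-4-benzyl-1,3-oxazolidin-2-one, propyne, ethynyltrimethylsilane and tigloyl chloride are taken as commercial.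

**Route**

Step 1
Reactants: 1 (S)-citramalic acid
Product: 2 (2S)-2-methylbutane-1,2,4-triol
Conditions: BH3·SMe2, B(OMe)3, THF, 0 °C to rt; MeOH
Reagents that add atoms: none
Why: Borane reduces both carboxylic acids chemoselectively to primary alcohols, and the quaternary carbinol carbon (later C10) is not involved and keeps its (S) configuration.

Step 2
Reactants: 2 (2S)-2-methylbutane-1,2,4-triol
Product: 3 2-[(4S)-2,2,4-trimethyl-1,3-dioxolan-4-yl]ethan-1-ol
Conditions: 2,2-dimethoxypropane, p-TsOH (cat.), acetone, rt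
Reagents that add atoms: 2,2-dimethoxypropane, COC(C)(C)OC
Why: Acid-catalysed transketalisation under thermodynamic control favours the five-membered dioxolane of the 1,2-diol over the six-membered dioxane, which leaves the primary hydroxyl (later C8) free.

Step 3
Reactants: 3 2-[(4S)-2,2,4-trimethyl-1,3-dioxolan-4-yl]ethan-1-ol
Product: 4 2-[(4S)-2,2,4-trimethyl-1,3-dioxolan-4-yl]acetaldehyde
Conditions: TEMPO (cat.), PhI(OAc)2, CH2Cl2, rt
Reagents that add atoms: none
Why: The oxoammonium-mediated oxidation stops at the aldehyde and does not touch the acetonide.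

Step 4
Reactants: 5 (4R)-4-benzyl-1,3-oxazolidin-2-one; 6 methyl 4-chloro-4-oxobutanoate
Product: 7 methyl 4-[(4R)-4-benzyl-2-oxo-1,3-oxazolidin-3-yl]-4-oxobutanoate
Conditions: Et3N, DMAP (cat.), CH2Cl2, 0 °C to rt
Reagents that add atoms: none
Why: DMAP-catalysed N-acylation of the oxazolidinone by the acid chloride, with the methyl ester inert.

Step 5
Reactants: 7 methyl 4-[(4R)-4-benzyl-2-oxo-1,3-oxazolidin-3-yl]-4-oxobutanoate; 4 2-[(4S)-2,2,4-trimethyl-1,3-dioxolan-4-yl]acetaldehyde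
Product: 10 (4R)-4-benzyl-3-{[(2S,3R)-5-oxo-2-{[(4S)-2,2,4-trimethyl-1,3-dioxolan-4-yl]methyl}oxolan-3-yl]carbonyl}-1,3-oxazolidin-2-one, via dibutylboron enolate 8 (not isolated), via syn-aldol adduct 9 (not isolated)
Conditions: Bu2BOTf, i-Pr2NEt, CH2Cl2, 0 °C; 4, −78 to 0 °C; pH 7 buffer, MeOH, H2O2; then PPTS (cat.), toluene, 60 °C
Reagents that add atoms: none
Why: Evans syn-aldol reaction in which the (Z)-boron enolate adds through a Zimmerman–Traxler chair on the face opposite the benzyl group of the (R)-auxiliary, setting C7 (R) and C8 (S) in a 7,8-syn relationship, after which the γ-hydroxy methyl ester closes to the trans-disubstituted γ-lactone.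

Step 6
Reactants: 10 (4R)-4-benzyl-3-{[(2S,3R)-5-oxo-2-{[(4S)-2,2,4-trimethyl-1,3-dioxolan-4-yl]methyl}oxolan-3-yl]carbonyl}-1,3-oxazolidin-2-one
Product: 11 S-ethyl (2S,3R)-5-oxo-2-{[(4S)-2,2,4-trimethyl-1,3-dioxolan-4-yl]methyl}oxolane-3-carbothioate
Conditions: EtSH, n-BuLi, THF, 0 °C
Reagents that add atoms: ethanethiol, CCS
Why: Lithium ethanethiolate attacks the exocyclic imide carbonyl, which is far more electrophilic than the lactone, and expels the auxiliary; the trans arrangement at C7/C8 is the thermodynamic one, so no epimerisation is expected.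

Step 7
Reactants: 12 propyne
Product: 14 2-[(1Z)-2-bromoprop-1-en-1-yl]-4,4,5,5-tetramethyl-1,3,2-dioxaborolane, via dibromo alkenylborane 13 (not isolated)
Conditions: BBr3, CH2Cl2, −78 °C to rt; pinacol, CH2Cl2, 0 °C
Reagents that add atoms: boron tribromide, BrB(Br)Br; pinacol, CC(C)(O)C(C)(C)O
Why: syn-Bromoboration of the terminal alkyne places boron on the terminal carbon and bromine on the internal carbon on the same side, and esterification with pinacol fixes the (Z)-alkenylboronate.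

Step 8
Reactants: 14 2-[(1Z)-2-bromoprop-1-en-1-yl]-4,4,5,5-tetramethyl-1,3,2-dioxaborolane; 15 ethynyltrimethylsilane
Product: 16 trimethyl[(3Z)-3-methyl-4-(4,4,5,5-tetramethyl-1,3,2-dioxaborolan-2-yl)but-3-en-1-yn-1-yl]silane
Conditions: PdCl2(PPh3)2 (cat.), CuI (cat.), i-Pr2NH, THF, rt
Reagents that add atoms: none
Why: Sonogashira coupling at the C–Br bond proceeds with retention of alkene geometry, and the pinacol boronate is inert in the absence of aqueous base.

Step 9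
Reactants: 16 trimethyl[(3Z)-3-methyl-4-(4,4,5,5-tetramethyl-1,3,2-dioxaborolan-2-yl)but-3-en-1-yn-1-yl]silane
Product: 17 [(3Z)-4-iodo-3-methylbut-3-en-1-yn-1-yl]trimethylsilane
Conditions: NaOH (aq.), I2, THF, 0 °C, short contact time
Reagents that add atoms: iodine, [I][I]
Why: Iododeboronation through the hydroxy ate complex replaces boron by iodine with retention, so that iodine ends up cis to the alkynyl group.

Step 10
Reactants: 17 [(3Z)-4-iodo-3-methylbut-3-en-1-yn-1-yl]trimethylsilane; 11 S-ethyl (2S,3R)-5-oxo-2-{[(4S)-2,2,4-trimethyl-1,3-dioxolan-4-yl]methyl}oxolane-3-carbothioate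
Product: 20 (4R,5S)-4-[(2Z)-3-methyl-5-(trimethylsilyl)pent-2-en-4-ynoyl]-5-{[(4S)-2,2,4-trimethyl-1,3-dioxolan-4-yl]methyl}oxolan-2-one, via alkenyllithium 18 (not isolated), via alkenylzinc chloride 19 (not isolated)
Conditions: 17, t-BuLi (2 equiv), Et2O, −78 °C; ZnCl2, THF, −78 to 0 °C; then 11, PdCl2(PPh3)2 (cat.), toluene, rt
Reagents that add atoms: none
Why: Fukuyama ketone synthesis in which zerovalent palladium inserts into the C–S bond of the thioester and the configurationally stable (Z)-alkenylzinc transfers its alkenyl group with retention, under neutral conditions that tolerate the lactone and the acetonide.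

Step 11
Reactants: 20 (4R,5S)-4-[(2Z)-3-methyl-5-(trimethylsilyl)pent-2-en-4-ynoyl]-5-{[(4S)-2,2,4-trimethyl-1,3-dioxolan-4-yl]methyl}oxolan-2-one
Product: 21 (4S,5S)-4-[(1S,2Z)-1-hydroxy-3-methyl-5-(trimethylsilyl)pent-2-en-4-yn-1-yl]-5-{[(4S)-2,2,4-trimethyl-1,3-dioxolan-4-yl]methyl}oxolan-2-one
Conditions: LiBH(s-Bu)3, THF, −78 °C; NH4Cl (aq.) at −78 °C
Reagents that add atoms: none
Why: 1,2-Reduction under Felkin–Anh control, in which the bulky hydride should attack the ketone anti to C8, the more substituted of the two ring carbons on C7, giving the 6,7-anti alcohol with (S) configuration at C6, while the β,β-disubstituted enone resists conjugate reduction.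

Step 12
Reactants: 21 (4S,5S)-4-[(1S,2Z)-1-hydroxy-3-methyl-5-(trimethylsilyl)pent-2-en-4-yn-1-yl]-5-{[(4S)-2,2,4-trimethyl-1,3-dioxolan-4-yl]methyl}oxolan-2-one; 22 tigloyl chloride [(2E)-2-methylbut-2-enoyl chloride]
Product: 23 (1S,2Z)-3-methyl-1-[(2S,3R)-5-oxo-2-{[(4S)-2,2,4-trimethyl-1,3-dioxolan-4-yl]methyl}oxolan-3-yl]-5-(trimethylsilyl)pent-2-en-4-yn-1-yl (2E)-2-methylbut-2-enoate
Conditions: pyridine, DMAP (cat.), CH2Cl2, 0 °C to rt
Reagents that add atoms: none
Why: DMAP-catalysed O-acylation of the secondary allylic alcohol with retention at C6, the tiglate being the stable (E)-isomer.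

Step 13
Reactants: 23 (1S,2Z)-3-methyl-1-[(2S,3R)-5-oxo-2-{[(4S)-2,2,4-trimethyl-1,3-dioxolan-4-yl]methyl}oxolan-3-yl]-5-(trimethylsilyl)pent-2-en-4-yn-1-yl (2E)-2-methylbut-2-enoate
Product: 27 (1S,2Z)-3-methyl-1-[(2S,3R)-4-methylidene-5-oxo-2-{[(4S)-2,2,4-trimethyl-1,3-dioxolan-4-yl]methyl}oxolan-3-yl]-5-(trimethylsilyl)pent-2-en-4-yn-1-yl (2E)-2-methylbut-2-enoate, via lithium enolate 24 (not isolated), via Mannich base 25 (not isolated), via ammonium iodide 26 (not isolated)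
Conditions: LiN(SiMe3)2, THF, −78 °C; CH2=NMe2+ I−, −78 to 0 °C; MeI, CH2Cl2/MeOH, rt; NaHCO3 (aq.), CH2Cl2
Reagents that add atoms: N,N-dimethylmethyleneiminium iodide, C=[N+](C)C.[I-]
Why: Eschenmoser methylenation, in which the lactone α-CH2 is the most acidic site (the tiglate has no α-hydrogen), its enolate undergoes a Mannich reaction with the iminium salt, and quaternisation followed by E1cB elimination gives the exocyclic methylene with no stereocentre left at C11.

Step 14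
Reactants: 27 (1S,2Z)-3-methyl-1-[(2S,3R)-4-methylidene-5-oxo-2-{[(4S)-2,2,4-trimethyl-1,3-dioxolan-4-yl]methyl}oxolan-3-yl]-5-(trimethylsilyl)pent-2-en-4-yn-1-yl (2E)-2-methylbut-2-enoate
Product: 28 (1S,2Z)-5-iodo-3-methyl-1-[(2S,3R)-4-methylidene-5-oxo-2-{[(4S)-2,2,4-trimethyl-1,3-dioxolan-4-yl]methyl}oxolan-3-yl]pent-2-en-4-yn-1-yl (2E)-2-methylbut-2-enoate
Conditions: N-iodosuccinimide, AgNO3 (cat.), acetone, rt, dark
Reagents that add atoms: N-iodosuccinimide, O=C1CCC(=O)N1I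
Why: Silver-catalysed iododesilylation, in which AgNO3 activates the silylalkyne towards electrophilic substitution by N-iodosuccinimide under neutral conditions.

Step 15
Reactants: 28 (1S,2Z)-5-iodo-3-methyl-1-[(2S,3R)-4-methylidene-5-oxo-2-{[(4S)-2,2,4-trimethyl-1,3-dioxolan-4-yl]methyl}oxolan-3-yl]pent-2-en-4-yn-1-yl (2E)-2-methylbut-2-enoate
Product: 29 (1S,2Z)-1-{(2S,3R)-2-[(2S)-2,3-dihydroxy-2-methylpropyl]-4-methylidene-5-oxooxolan-3-yl}-5-iodo-3-methylpent-2-en-4-yn-1-yl (2E)-2-methylbut-2-enoate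
Conditions: AcOH/H2O (4:1), 40 °C
Reagents that add atoms: none
Why: Aqueous acid hydrolyses the isopropylidene ketal, while the esters, the iodoalkyne and the methylene lactone are stable to these conditions.

Step 16
Reactants: 29 (1S,2Z)-1-{(2S,3R)-2-[(2S)-2,3-dihydroxy-2-methylpropyl]-4-methylidene-5-oxooxolan-3-yl}-5-iodo-3-methylpent-2-en-4-yn-1-yl (2E)-2-methylbut-2-enoate
Product: 30 (1S,2Z)-1-{(2S,3R)-2-[(2S)-2-hydroxy-2-methyl-3-oxopropyl]-4-methylidene-5-oxooxolan-3-yl}-5-iodo-3-methylpent-2-en-4-yn-1-yl (2E)-2-methylbut-2-enoate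
Conditions: SO3·pyridine, DMSO, i-Pr2NEt, CH2Cl2, 0 °C
Reagents that add atoms: none
Why: Parikh–Doering oxidation converts the primary alcohol into the aldehyde, cannot oxidise the tertiary C10 alcohol and does not cleave the 1,2-diol.

Step 17
Reactants: 30 (1S,2Z)-1-{(2S,3R)-2-[(2S)-2-hydroxy-2-methyl-3-oxopropyl]-4-methylidene-5-oxooxolan-3-yl}-5-iodo-3-methylpent-2-en-4-yn-1-yl (2E)-2-methylbut-2-enoate
Product: 31 (6S,7R,8S,10S)-1,10-dihydroxy-6-[(2E)-2-methylbut-2-enoyloxy]germacra-4Z,11(13)-dien-2-yn-12,8-olide (both C1 epimers)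
Conditions: CrCl2 (excess), NiCl2 (cat.), THF, rt, slow addition at high dilution
Reagents that add atoms: none
Why: Intramolecular Nozaki–Hiyama–Kishi reaction, in which divalent chromium converts the iodoalkyne into an alkynylchromium species that adds only to the aldehyde, the (Z)-alkene, the trans-lactone and the quaternary C10 pre-organise the chain as in closures of ten-membered enediyne rings, and the new C1 carbinol centre is left uncontrolled because step 18 removes it.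

Step 18
Reactants: 31 (6S,7R,8S,10S)-1,10-dihydroxy-6-[(2E)-2-methylbut-2-enoyloxy]germacra-4Z,11(13)-dien-2-yn-12,8-olide
Product: 32 (6S,7R,8S,10S)-10-hydroxy-1-oxo-6-[(2E)-2-methylbut-2-enoyloxy]germacra-4Z,11(13)-dien-2-yn-12,8-olide
Conditions: MnO2, CH2Cl2, rt
Reagents that add atoms: none
Why: MnO2 oxidises the activated propargylic secondary alcohol selectively and leaves the tertiary alcohol untouched, without glycol cleavage.

Step 19
Reactants: 32 (6S,7R,8S,10S)-10-hydroxy-1-oxo-6-[(2E)-2-methylbut-2-enoyloxy]germacra-4Z,11(13)-dien-2-yn-12,8-olide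
Product: 33 (6S,7R,8S,10S)-3,10-epoxy-1-oxo-6-[(2E)-2-methylbut-2-enoyloxy]germacra-2,4Z,11(13)-trien-12,8-olide (target)
Conditions: Ph3PAuNTf2 (5 mol%), toluene, rt
Reagents that add atoms: none
Why: The cationic monovalent gold centre π-activates the ynone triple bond and the C10 hydroxyl adds anti to gold at C3, the β-carbon of the ynone, to give a vinylgold oxonium ion that is protodeaurated at C2, releasing the enol ether and the catalyst. The closest known reaction type is the gold-catalysed cycloisomerisation of acyclic α′-hydroxy ynones to 3(2H)-furanones, here run across a ring that is already closed. The five-membered ring O–C3=C2–C1(=O)–C10 closes in the 5-endo-dig mode by O–C3 bond formation, and the two alkyne carbons become the C2=C3 enol ether. No stereocentre is formed: C10 comes unchanged from (S)-citramalic acid, C6, C7 and C8 are untouched, and the geometry of C2=C3 is fixed by the new ring. The step needs attack of the hydroxyl at C3 and not at C2, and no participation of the ester or lactone carbonyl groups; the polarisation of the ynone, the impossibility of a 4-exo closure at C2 and the α′ position of the only free hydroxyl secure this. Release of the angle strain of the bent cycloalkyne adds driving force, and the neutral conditions should leave the methylene lactone, the tiglate and the (Z)-alkene intact.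

**Compound list**

1 | (S)-citramalic acid [(2S)-2-hydroxy-2-methylbutanedioic acid] | C[C@](O)(CC(=O)O)C(=O)O | starting material
2 | (2S)-2-methylbutane-1,2,4-triol | OCC[C@](C)(O)CO | intermediate
3 | 2-[(4S)-2,2,4-trimethyl-1,3-dioxolan-4-yl]ethan-1-ol | OCC[C@]1(C)OC(C)(C)OC1 | intermediate
4 | 2-[(4S)-2,2,4-trimethyl-1,3-dioxolan-4-yl]acetaldehyde | O=CC[C@]1(C)OC(C)(C)OC1 | intermediate
5 | (4R)-4-benzyl-1,3-oxazolidin-2-one | O=C1N[C@H](Cc2ccccc2)CO1 | starting material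
6 | methyl 4-chloro-4-oxobutanoate | COC(=O)CCC(Cl)=O | starting material
7 | methyl 4-[(4R)-4-benzyl-2-oxo-1,3-oxazolidin-3-yl]-4-oxobutanoate | COC(=O)CCC(=O)N1C(=O)OC[C@H]1Cc1ccccc1 | intermediate
8 | dibutylboron (Z)-enolate of 7 | COC(=O)C/C=C(\OB(CCCC)CCCC)N1C(=O)OC[C@H]1Cc1ccccc1 | intermediate (not isolated)
9 | methyl (3R,4S)-3-{[(4R)-4-benzyl-2-oxo-1,3-oxazolidin-3-yl]carbonyl}-4-hydroxy-5-[(4S)-2,2,4-trimethyl-1,3-dioxolan-4-yl]pentanoate | COC(=O)C[C@@H](C(=O)N1C(=O)OC[C@H]1Cc1ccccc1)[C@@H](O)C[C@]1(C)OC(C)(C)OC1 | intermediate (not isolated)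
10 | (4R)-4-benzyl-3-{[(2S,3R)-5-oxo-2-{[(4S)-2,2,4-trimethyl-1,3-dioxolan-4-yl]methyl}oxolan-3-yl]carbonyl}-1,3-oxazolidin-2-one | O=C1O[C@@H](C[C@]2(C)OC(C)(C)OC2)[C@H](C(=O)N2C(=O)OC[C@H]2Cc2ccccc2)C1 | intermediate
11 | S-ethyl (2S,3R)-5-oxo-2-{[(4S)-2,2,4-trimethyl-1,3-dioxolan-4-yl]methyl}oxolane-3-carbothioate | O=C1O[C@@H](C[C@]2(C)OC(C)(C)OC2)[C@H](C(=O)SCC)C1 | intermediate
12 | propyne | CC#C | starting material
13 | dibromo[(1Z)-2-bromoprop-1-en-1-yl]borane | C/C(Br)=C/B(Br)Br | intermediate (not isolated)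
14 | 2-[(1Z)-2-bromoprop-1-en-1-yl]-4,4,5,5-tetramethyl-1,3,2-dioxaborolane | C/C(Br)=C/B1OC(C)(C)C(C)(C)O1 | intermediate
15 | ethynyltrimethylsilane | C#C[Si](C)(C)C | starting material
16 | trimethyl[(3Z)-3-methyl-4-(4,4,5,5-tetramethyl-1,3,2-dioxaborolan-2-yl)but-3-en-1-yn-1-yl]silane | C/C(C#C[Si](C)(C)C)=C/B1OC(C)(C)C(C)(C)O1 | intermediate
17 | [(3Z)-4-iodo-3-methylbut-3-en-1-yn-1-yl]trimethylsilane | C/C(C#C[Si](C)(C)C)=C/I | intermediate
18 | [(1Z)-2-methyl-4-(trimethylsilyl)but-1-en-3-yn-1-yl]lithium | C/C(C#C[Si](C)(C)C)=C/[Li] | intermediate (not isolated)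
19 | chloro[(1Z)-2-methyl-4-(trimethylsilyl)but-1-en-3-yn-1-yl]zinc | C/C(C#C[Si](C)(C)C)=C/[Zn]Cl | intermediate (not isolated)
20 | (4R,5S)-4-[(2Z)-3-methyl-5-(trimethylsilyl)pent-2-en-4-ynoyl]-5-{[(4S)-2,2,4-trimethyl-1,3-dioxolan-4-yl]methyl}oxolan-2-one | O=C1O[C@@H](C[C@]2(C)OC(C)(C)OC2)[C@H](C(=O)/C=C(C)\C#C[Si](C)(C)C)C1 | intermediate
21 | (4S,5S)-4-[(1S,2Z)-1-hydroxy-3-methyl-5-(trimethylsilyl)pent-2-en-4-yn-1-yl]-5-{[(4S)-2,2,4-trimethyl-1,3-dioxolan-4-yl]methyl}oxolan-2-one | O=C1O[C@@H](C[C@]2(C)OC(C)(C)OC2)[C@H]([C@@H](O)/C=C(C)\C#C[Si](C)(C)C)C1 | intermediate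
22 | tigloyl chloride [(2E)-2-methylbut-2-enoyl chloride] | C/C=C(\C)C(Cl)=O | starting material
23 | (1S,2Z)-3-methyl-1-[(2S,3R)-5-oxo-2-{[(4S)-2,2,4-trimethyl-1,3-dioxolan-4-yl]methyl}oxolan-3-yl]-5-(trimethylsilyl)pent-2-en-4-yn-1-yl (2E)-2-methylbut-2-enoate | O=C1O[C@@H](C[C@]2(C)OC(C)(C)OC2)[C@H]([C@@H](OC(=O)/C(C)=C/C)/C=C(C)\C#C[Si](C)(C)C)C1 | intermediate
24 | lithium enolate of lactone 23 | [Li]OC1=C[C@@H]([C@@H](OC(=O)/C(C)=C/C)/C=C(C)\C#C[Si](C)(C)C)[C@H](C[C@]2(C)OC(C)(C)OC2)O1 | intermediate (not isolated)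
25 | α-(dimethylaminomethyl) lactone from 23 (Mannich base, C11 epimers) | O=C1O[C@@H](C[C@]2(C)OC(C)(C)OC2)[C@H]([C@@H](OC(=O)/C(C)=C/C)/C=C(C)\C#C[Si](C)(C)C)C1CN(C)C | intermediate (not isolated)
26 | α-(trimethylammoniomethyl) lactone iodide from 25 | O=C1O[C@@H](C[C@]2(C)OC(C)(C)OC2)[C@H]([C@@H](OC(=O)/C(C)=C/C)/C=C(C)\C#C[Si](C)(C)C)C1C[N+](C)(C)C.[I-] | intermediate (not isolated)
27 | (1S,2Z)-3-methyl-1-[(2S,3R)-4-methylidene-5-oxo-2-{[(4S)-2,2,4-trimethyl-1,3-dioxolan-4-yl]methyl}oxolan-3-yl]-5-(trimethylsilyl)pent-2-en-4-yn-1-yl (2E)-2-methylbut-2-enoate | O=C1O[C@@H](C[C@]2(C)OC(C)(C)OC2)[C@H]([C@@H](OC(=O)/C(C)=C/C)/C=C(C)\C#C[Si](C)(C)C)C1=C | intermediate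
28 | (1S,2Z)-5-iodo-3-methyl-1-[(2S,3R)-4-methylidene-5-oxo-2-{[(4S)-2,2,4-trimethyl-1,3-dioxolan-4-yl]methyl}oxolan-3-yl]pent-2-en-4-yn-1-yl (2E)-2-methylbut-2-enoate | O=C1O[C@@H](C[C@]2(C)OC(C)(C)OC2)[C@H]([C@@H](OC(=O)/C(C)=C/C)/C=C(C)\C#CI)C1=C | intermediate
29 | (1S,2Z)-1-{(2S,3R)-2-[(2S)-2,3-dihydroxy-2-methylpropyl]-4-methylidene-5-oxooxolan-3-yl}-5-iodo-3-methylpent-2-en-4-yn-1-yl (2E)-2-methylbut-2-enoate | O=C1O[C@@H](C[C@](C)(O)CO)[C@H]([C@@H](OC(=O)/C(C)=C/C)/C=C(C)\C#CI)C1=C | intermediate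
30 | (1S,2Z)-1-{(2S,3R)-2-[(2S)-2-hydroxy-2-methyl-3-oxopropyl]-4-methylidene-5-oxooxolan-3-yl}-5-iodo-3-methylpent-2-en-4-yn-1-yl (2E)-2-methylbut-2-enoate | O=C1O[C@@H](C[C@](C)(O)C=O)[C@H]([C@@H](OC(=O)/C(C)=C/C)/C=C(C)\C#CI)C1=C | intermediate
31 | (6S,7R,8S,10S)-1,10-dihydroxy-6-[(2E)-2-methylbut-2-enoyloxy]germacra-4Z,11(13)-dien-2-yn-12,8-olide (C1 epimers) | C=C1C(=O)O[C@H]2C[C@](C)(O)C(O)C#C/C(C)=C\[C@H](OC(=O)/C(C)=C/C)[C@H]12 | intermediate
32 | (6S,7R,8S,10S)-10-hydroxy-1-oxo-6-[(2E)-2-methylbut-2-enoyloxy]germacra-4Z,11(13)-dien-2-yn-12,8-olide | C=C1C(=O)O[C@H]2C[C@](C)(O)C(=O)C#C/C(C)=C\[C@H](OC(=O)/C(C)=C/C)[C@H]12 | intermediate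
33 | (6S,7R,8S,10S)-3,10-epoxy-1-oxo-6-[(2E)-2-methylbut-2-enoyloxy]germacra-2,4Z,11(13)-trien-12,8-olide | C=C1C(=O)O[C@H]2C[C@]3(C)OC(=CC3=O)/C(C)=C\[C@H](OC(=O)/C(C)=C/C)[C@H]12 | target

**Step count and risks**

Total step count: 19. Longest linear sequence: 15 steps (steps 1–3, 5, 6, 10–19).

Steps most likely to fail:

1. Step 17 (macrocyclisation). Closure of the bent ten-membered cycloalkyne may be slower than intermolecular coupling and simple reduction of the C–I bond, and the low-valent metals may attack the allylic ester. The fallback sets out from 28 and comes back at 33; it closes the ring through a (Z)-alkenyl iodide, the most reliable partner of this reaction, and forms the furanone afterwards, still as the last ring, by an oxidative Wacker-type cyclisation. Hydroboration of 28 with dicyclohexylborane (THF, 0 °C) should give the α-iodoalkenylborane F1, and protonolysis with AcOH the (Z)-iodoalkene F2. AcOH/H2O should then release the diol F3, and Parikh–Doering oxidation should give the hydroxy aldehyde F4. CrCl2 with NiCl2 (cat.) in THF/DMSO at high dilution should close the ring to the (2Z,4Z)-dienol F5, and MnO2 should give the α′-hydroxy dienone F6. Finally PdCl2(MeCN)2 (cat.), CuCl (cat.), Na2HPO4 and O2 in DME should add the C10 hydroxyl to C3 and restore the C2=C3 double bond by β-hydride elimination, giving 33.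

2. Step 11 (facial selectivity at C6). The two ring carbons flanking C7 differ only moderately in size, so hydride may add to the other face of the ketone, and conjugate reduction or translactonisation by the new alkoxide may interfere. The fallback sets out from 20 and comes back at 23; it no longer depends on the facial selectivity, because the unwanted epimer is inverted while the ester is installed. Luche reduction of 20 (NaBH4, CeCl3·7H2O, MeOH, −78 °C) should give both carbinol epimers without conjugate reduction. The (1S)-epimer 21 is acylated as in step 12. The (1R)-epimer F7 is esterified with tiglic acid under Mitsunobu conditions (PPh3, diisopropyl azodicarboxylate, toluene, 0 °C), which inverts C6 and gives the same ester 23.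

3. Step 13 (methylenation beside the tiglate). γ-Deprotonation of the tiglate, O-to-C acyl transfer from the ester to the lactone enolate or loss of the allylic ester may compete with enolate trapping. The fallback sets out from 21 and comes back at 27; it carries C6 as a silyl ether through the enolate chemistry and installs the tiglate afterwards. TBSOTf and 2,6-lutidine (CH2Cl2, −78 °C) should give the silyl ether F8. LiN(SiMe3)2 should give the lithium enolate F9, CH2=NMe2+ I− the Mannich base F10, MeI the ammonium iodide F11 and NaHCO3 the methylene lactone silyl ether F12. HF·pyridine (THF, 0 °C) should release the methylene lactone alcohol F13 without forming an alkoxide, and tigloyl chloride 22 with pyridine and DMAP (cat.) should give 27.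

**Further compounds**

F1 | step 17 | (1S,2Z,4Z)-5-(dicyclohexylboranyl)-5-iodo-3-methyl-1-[(2S,3R)-4-methylidene-5-oxo-2-{[(4S)-2,2,4-trimethyl-1,3-dioxolan-4-yl]methyl}oxolan-3-yl]penta-2,4-dien-1-yl (2E)-2-methylbut-2-enoate | O=C1O[C@@H](C[C@]2(C)OC(C)(C)OC2)[C@H]([C@@H](OC(=O)/C(C)=C/C)/C=C(C)\C=C(/I)B(C2CCCCC2)C2CCCCC2)C1=C
F2 | step 17 | (1S,2Z,4Z)-5-iodo-3-methyl-1-[(2S,3R)-4-methylidene-5-oxo-2-{[(4S)-2,2,4-trimethyl-1,3-dioxolan-4-yl]methyl}oxolan-3-yl]penta-2,4-dien-1-yl (2E)-2-methylbut-2-enoate | O=C1O[C@@H](C[C@]2(C)OC(C)(C)OC2)[C@H]([C@@H](OC(=O)/C(C)=C/C)/C=C(C)\C=C/I)C1=C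
F3 | step 17 | (1S,2Z,4Z)-1-{(2S,3R)-2-[(2S)-2,3-dihydroxy-2-methylpropyl]-4-methylidene-5-oxooxolan-3-yl}-5-iodo-3-methylpenta-2,4-dien-1-yl (2E)-2-methylbut-2-enoate | O=C1O[C@@H](C[C@](C)(O)CO)[C@H]([C@@H](OC(=O)/C(C)=C/C)/C=C(C)\C=C/I)C1=C
F4 | step 17 | (1S,2Z,4Z)-1-{(2S,3R)-2-[(2S)-2-hydroxy-2-methyl-3-oxopropyl]-4-methylidene-5-oxooxolan-3-yl}-5-iodo-3-methylpenta-2,4-dien-1-yl (2E)-2-methylbut-2-enoate | O=C1O[C@@H](C[C@](C)(O)C=O)[C@H]([C@@H](OC(=O)/C(C)=C/C)/C=C(C)\C=C/I)C1=C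
F5 | step 17 | (6S,7R,8S,10S)-1,10-dihydroxy-6-[(2E)-2-methylbut-2-enoyloxy]germacra-2Z,4Z,11(13)-trien-12,8-olide (C1 epimers) | C=C1C(=O)O[C@H]2C[C@](C)(O)C(O)/C=C\C(C)=C/[C@H](OC(=O)/C(C)=C/C)[C@H]12
F6 | step 17 | (6S,7R,8S,10S)-10-hydroxy-1-oxo-6-[(2E)-2-methylbut-2-enoyloxy]germacra-2Z,4Z,11(13)-trien-12,8-olide | C=C1C(=O)O[C@H]2C[C@](C)(O)C(=O)/C=C\C(C)=C/[C@H](OC(=O)/C(C)=C/C)[C@H]12
F7 | step 11 | (4S,5S)-4-[(1R,2Z)-1-hydroxy-3-methyl-5-(trimethylsilyl)pent-2-en-4-yn-1-yl]-5-{[(4S)-2,2,4-trimethyl-1,3-dioxolan-4-yl]methyl}oxolan-2-one | O=C1O[C@@H](C[C@]2(C)OC(C)(C)OC2)[C@H]([C@H](O)/C=C(C)\C#C[Si](C)(C)C)C1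
F8 | step 13 | (4R,5S)-4-[(1S,2Z)-1-{[tert-butyl(dimethyl)silyl]oxy}-3-methyl-5-(trimethylsilyl)pent-2-en-4-yn-1-yl]-5-{[(4S)-2,2,4-trimethyl-1,3-dioxolan-4-yl]methyl}oxolan-2-one | O=C1O[C@@H](C[C@]2(C)OC(C)(C)OC2)[C@H]([C@@H](O[Si](C)(C)C(C)(C)C)/C=C(C)\C#C[Si](C)(C)C)C1
F9 | step 13 | lithium enolate of lactone F8 | [Li]OC1=C[C@@H]([C@@H](O[Si](C)(C)C(C)(C)C)/C=C(C)\C#C[Si](C)(C)C)[C@H](C[C@]2(C)OC(C)(C)OC2)O1
F10 | step 13 | α-(dimethylaminomethyl) lactone from F8 (Mannich base, C11 epimers) | O=C1O[C@@H](C[C@]2(C)OC(C)(C)OC2)[C@H]([C@@H](O[Si](C)(C)C(C)(C)C)/C=C(C)\C#C[Si](C)(C)C)C1CN(C)C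
F11 | step 13 | α-(trimethylammoniomethyl) lactone iodide from F10 | O=C1O[C@@H](C[C@]2(C)OC(C)(C)OC2)[C@H]([C@@H](O[Si](C)(C)C(C)(C)C)/C=C(C)\C#C[Si](C)(C)C)C1C[N+](C)(C)C.[I-]
F12 | step 13 | (4R,5S)-4-[(1S,2Z)-1-{[tert-butyl(dimethyl)silyl]oxy}-3-methyl-5-(trimethylsilyl)pent-2-en-4-yn-1-yl]-3-methylidene-5-{[(4S)-2,2,4-trimethyl-1,3-dioxolan-4-yl]methyl}oxolan-2-one | O=C1O[C@@H](C[C@]2(C)OC(C)(C)OC2)[C@H]([C@@H](O[Si](C)(C)C(C)(C)C)/C=C(C)\C#C[Si](C)(C)C)C1=C
F13 | step 13 | (4S,5S)-4-[(1S,2Z)-1-hydroxy-3-methyl-5-(trimethylsilyl)pent-2-en-4-yn-1-yl]-3-methylidene-5-{[(4S)-2,2,4-trimethyl-1,3-dioxolan-4-yl]methyl}oxolan-2-one | O=C1O[C@@H](C[C@]2(C)OC(C)(C)OC2)[C@H]([C@@H](O)/C=C(C)\C#C[Si](C)(C)C)C1=C
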